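Reckon this flask by what the reagent still pulls, not by what was charged.

    starting material + reagent ⇌ target (K1 = 13 /M, k1 = 0.69 /M/s)
    second substrate + reagent ⇌ second product (K2 = 18 /M, k2 = 0.82 /M/s)
    starting material ⇌ dormant form (K3 = 0.54, k3 = 0.27 /s)
    target ⇌ isomer of the product (K4 = 0.10, k4 = 0.010 /s)

starting material 18 mM; reagent 1.50 equiv; second substrate 1.00 equiv (in portions, 4); time 25 min; the portions of second substrate follow each other after 10 s, the first at the start

- what has gone from starting material into another species counts as reacted, even if it can come back
- the reaction counts as stopped when no species that holds the starting material changes by six tenths of a point or more over the second half of the time
- run time (flask): 25 min

1. why nothing more happens at 25 min, or that something still does (it is still moving / forward and back rates have come level / all of the starting material has reacted / the reagent has run out first)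
2. share of the starting material used up at 25 min
3. target at 25 min, in percent of the starting material charged

We reckon at equilibrium, because the forward half-lives, 0.62 min for starting material by the main step, 0.52 min for the second substrate and 1.2 min for target going to its isomer, are short against the 25 min of the run, and the forward half-life of starting material going to the dormant form is 2.6 s. We count everything in parts of the starting material charged, so the constant of the main step becomes 0.234 and that of the second step 0.324.

With the main step by itself and the reagent held at its charge, the target stands to free starting material as 0.351 to one, which makes the target 26.0%. The dormant form then takes 0.54 for each part of free starting material, so the target falls to 18.6%. The isomer takes 0.10 of each part of target, which leaves 18.2%.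

The second substrate then claims 0.327 of reagent, and with what target and isomer hold, the free reagent comes to 0.972. But that overshoots, because at that reagent the target is 12.7% and the balance returns 1.12.

So we replace the swinging reagent by its mean, 1.05. The pull, meaning the main constant times the free reagent, which is the target held per part of free starting material (an apparent equilibrium constant), is then 0.245. It gives target 13.5% and conversion 44.7%. To check the error, we put the mean back: the balance returns 1.10, and that gives target 14.1%, so we commit to a target between those two figures.

The forecast said forward and back rates have come level, with conversion 45% (from 43.5% to 46.5%) and target 14% (from 13.3% to 14.7%), reasoning that “the portionwise addition has been forgotten and the flask sits at equilibrium”.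

The simulation gives forward and back rates have come level, with conversion 45.0% and target 14.0%, and the portions change no conversion. The flask keeps 72% of its reagent, a pull of 0.254 against our 0.245. The neighbour charged with 6.00 equiv of reagent takes the same reckoning: its balances return 4.84 and 4.94, so its pull is 1.14 and its target 40.9%. Simulated, that neighbour gives target 41.1% at conversion 64.4%.

The constants used here were set for the occasion.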